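Drimane numbering is used throughout: ring A = C1–C5 and C10, ring B = C5–C10, C11 = the OCH2 carbon, C12 = the methyl on C8.

## Structural features

The target is a 7-O-alkyl umbelliferone whose alkyl part is an ent-drimane sesquiterpene: a trans-fused decalin in which ring A is a cyclohexanone (C3 carbonyl, gem-dimethyl at C4) and ring B is a cyclohexene with a trisubstituted C7=C8 bond carrying C12. The rings share C5–C10; C10 is quaternary (angular methyl) and C9 carries the C11 methylene that is bound through oxygen to C7 of the coumarin. The three stereocentres C5 (S), C10 (R) and C9 (R) are contiguous: H5 and the C10 methyl are trans, and the C11 arm on C9 is cis to the C10 methyl, that is equatorial. Fragile points are the coumarin lactone (opened by hydroxide, alkoxide or hydride) and the C9–H bond, which is allylic and, at the aldehyde oxidation level, also α to a carbonyl, so that epimerisation and migration of the alkene into conjugation are possible. The C3 ketone must also be told apart from any carbonyl at C11. The real difficulty is the absolute configuration of the quaternary C10 and the relay of that information to C5 and C9 on a skeleton without heteroatom handles near these centres. The key step exploits ring A: the C3 carbonyl and the quaternary C10 stand 1,4 in a six-membered ring, which is the retron of a [4+2] addition of a 1-amino-3-siloxybutadiene (C1–C4) to an α-methyl enal (C10=C5). The E geometry of that enal fixes the trans relation of C9 and C6 that later becomes the trans ring fusion.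

## Logic of the disconnections

19 is cut at the C11–O(aryl) bond into 17 and 18. The lactone of 18 would not survive the hydride, enolate and ylide chemistry used earlier, so the arene is attached last. This removes the whole aromatic part and leaves a C15 alcohol. The forward step must substitute a β-branched primary carbinol under neutral conditions without touching the C3 ketone or the C9–H bond.

17 is traced to 16 by changing C11 from alcohol to aldehyde; no skeletal bond is cut. The reason is that the ring-forming step delivers C11 as a carbonyl. The forward reduction must take the aldehyde and leave the hindered C3 ketone, and it must be faster than enolisation at C9.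

16 is cut at C8–C9 to give 15. C9 is α to the C11 carbonyl and so corresponds to the nucleophilic carbon of an enol ether, and C8 is one end of an alkyne; closing this bond leaves the alkene at C7=C8. The bicycle becomes a monocycle and the C9 stereocentre disappears. The forward step must close in the 6-endo mode, place the C11 arm equatorial, and release the aldehyde without epimerisation.

15 is traced to 14 by reintroducing the C1=C2 double bond. The enone is what the cycloaddition provides, and it blocks enolisation toward C2 in the next disconnection. The forward step must deliver hydride in the conjugate sense and spare the alkyne and the enol ether.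

14 is cut at both C4–CH3 bonds to give 12, by way of 13. In 12 the only acidic hydrogens are at C4, because C2 is vinylic and C10 is quaternary. The cut removes a quaternary carbon. The forward step needs two enolate methylations, the second next to the substituted C5.

12 is cut at C9=C11 to give 11. One-carbon homologation brings in C11 and converts the electrophilic formyl carbon C9 into a nucleophilic enol ether carbon. The ylide must choose the aldehyde over the enone carbonyl.

11 is cut at C1–C10 and C4–C5 to give 9 and 4, by way of 10. This removes ring A and both of its stereocentres and leaves two achiral, acyclic components. The forward step must control the face of a trisubstituted enal by a catalyst and must have a single regiochemistry. It also needs a diene that tolerates a cationic Lewis acid, which is why the nitrogen of 9 is a carbamate and not a basic dialkylamine.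

9 is cut at the O–Si bond to give 8. The forward step is kinetic enolisation of a methyl ketone and O-silylation.

8 is cut at the N–C(=O) bond to give 7. The forward step must acylate nitrogen and not oxygen or carbon.

7 is cut at the N–C(vinyl) bond to give 5 and 6, both commercial. The forward step is an addition–elimination on a β-alkoxy enone.

4 is cut at C5=C10 to give 1 and 2, by way of 3. A formyl-stabilised ylide gives the E alkene. The demand is that 3, a β,γ-alkynyl aldehyde that isomerises easily to an allene, is made and consumed in the same flask.

## Other disconnections considered

Alternative 1: The cut goes through C1–C2 and C9–C10, so both rings are opened to the acyclic β-keto ester A1. A1 already holds the umbelliferyl ether at C11, the gem-dimethyl group at C4 and one stereocentre, C5, which bears an isopropenyl group (C10 and C1).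
- Forward step: Mn(OAc)3 (trivalent manganese) would oxidise the β-keto ester to the C2 radical, which would add to the isopropenyl CH2 (C1). The tertiary C10 radical would then add to C9 of the E alkene, and Cu(OAc)2 (divalent copper) would oxidise the C8 radical to an alkene, giving A2.
- In its favour: two rings, two C–C bonds and the quaternary centre would form in one operation. The aryl ether is in place beforehand, so no late substitution at the hindered C11 is needed; on this point the alternative is better than the chosen plan. Only removal of the ester would remain after the key step, so its endgame is also shorter.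
- Against it here: everything depends on making the acyclic C5 centre, next to a quaternary carbon, as a single enantiomer, which is a problem of the same weight as the one it replaces. The relay from C5 to C10 and C9 passes through a planar tertiary radical and a chair-like arrangement that is plausible but not assured. The final oxidation can remove hydrogen from C7, C12 or C9, so the alkene position is not secured. An electron-rich aryl allyl ether and a coumarin would meet a stoichiometric one-electron oxidant in hot acetic acid.
- Comparison: structurally the alternative closes two rings against one and sets the same number of stereocentres in its key step (two), so it is the equal or the better there. Mechanistically it relies on substrate-controlled radical diastereoselection, whereas the chosen plan relies on catalyst-controlled facial selection in a pericyclic step with close precedent. In step count it is shorter after the key step and longer and less certain before it.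

Alternative 2: The cut goes through C7–C8 and C9–C10, a retro-[4+2] of ring B, and leads to the ring A diene A3 and the ynal A4.
- Forward step: a Brønsted-acid-assisted chiral boron Lewis acid would activate A4, and cycloaddition would give the 1,4-cyclohexadiene A5 with alkenes at C5=C6 and C8=C9.
- In its favour: two simple achiral partners are joined convergently. The gem-dimethyl group and the C3 oxygen are present from the start, so no C4 methylation is needed; on this point it is better than the chosen plan. C11 arrives at the aldehyde level, and the regiochemistry is reinforced because the unsubstituted diene terminus C7 pairs with the β-carbon C8.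
- Against it here: the diene is tetrasubstituted at C5=C10 and flanked by the gem-dimethyl group, so the reactive s-cis form is disfavoured, and the quaternary centre would have to form at a fully substituted diene terminus. The key step sets only C10. C5 would need a face-selective hydrogen delivery to a hindered alkene in the presence of an enal. C9 would need the C8=C9 bond to be moved to C7=C8 with control of the new C9–H, and deprotonation of such an enal is expected to favour the C12 methyl, which lies cis to the formyl group.
- Comparison: both plans use a Lewis-acid-catalysed enantioselective [4+2] on an aldehyde, so they are equal in reaction type. The alternative reaches its key step in fewer operations, which is a point in its favour. It postpones two of the three stereocentres, where the chosen plan postpones one, and its endgame is at least as long and less predictable.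

Alternative 3: The cut is at C9–C10 alone, and ring A is traced to the arene of the phenol A6, which carries a (Z)-vinyl epoxide side chain at C5.
- Forward step: Pd2(dba)3 (zerovalent palladium) with the chiral bis(diphenylphosphinobenzoyl)diaminocyclohexane ligand would open the epoxide to a C7–C8–C9 allyl complex, and the para carbon C10 of the phenol would attack C9 to give the cross-conjugated dienone A7.
- In its favour: ring B, the quaternary centre, C9, the C7=C8 alkene and the free C11 alcohol would all appear in one catalytic step. C9 and C11 would be finished without an epimerisable aldehyde, which is better than the chosen plan. The remaining work would be short: saturation of C1=C2, then reductive methylation of the C4=C5 enone (Li in liquid NH3, then MeI), which adds the second C4 methyl and sets H5 trans in a well-understood way.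
- Against it here: C-alkylation at a methyl-bearing para carbon must outrun intermolecular O-alkylation. The allyl unit is substituted at both ends, so its faces cannot interconvert easily; C9 would then follow the epoxide configuration, and A6 would have to be made as one enantiomer with a defined alkene geometry. The relative configuration of C9 and C10 would rest on a ligand pocket that is untested for adjacent tertiary and quaternary centres.
- Comparison: on the C9 problem and on the length after the key step the alternative is better. On access to the key-step precursor and on closeness of precedent for the key step the chosen plan is better. Overall step counts would be comparable.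

Key step: step 5

Assumption: (salen) denotes the dianion of N,N'-bis(3,5-di-tert-butylsalicylidene)-trans-cyclohexane-1,2-diamine; the (S,S) complex is taken to expose the enal face that leads to (1S,6R)-11, and the equally accessible (R,R) complex is to be used if the facial sense is the opposite.

Assumption: compounds 12 to 15 are carried as E/Z mixtures about C9=C11, which is acceptable because this geometry is lost in step 9.

## Route

Step 1
Reactants: 1 pent-3-yn-1-ol; 2 2-(triphenylphosphoranylidene)propanal
Product: 4 (E)-2-methylhept-2-en-5-ynal, via pent-3-ynal 3 (not isolated)
Conditions: DMP, 2 present from the start, CH2Cl2, 0 °C → rt, then 40 °C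
Reagents that add atoms: none
Why: Periodinane oxidation gives the β,γ-alkynyl aldehyde 3, which is trapped as it forms by the formyl-stabilised ylide in a Wittig reaction; stabilised ylides give the E trisubstituted alkene, and the enal product is a much poorer electrophile toward 2 than 3, so a second olefination should be slow.

Step 2
Reactants: 5 (E)-4-methoxybut-3-en-2-one; 6 benzylamine
Product: 7 (Z)-4-(benzylamino)but-3-en-2-one
Conditions: CH2Cl2, 0 °C → rt
Reagents that add atoms: none
Why: Addition–elimination of the amine on the β-methoxy enone (vinylogous transamidation); the product is held in the Z form by an N–H···O hydrogen bond.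

Step 3
Reactants: 7 (Z)-4-(benzylamino)but-3-en-2-one
Product: 8 methyl benzyl[(1E)-3-oxobut-1-en-1-yl]carbamate
Conditions: NaN(SiMe3)2, THF, −78 °C; then ClCO2Me, −78 → 0 °C
Reagents that add atoms: methyl chloroformate, COC(=O)Cl
Why: N-Acylation of the sodium salt of a vinylogous amide with a chloroformate gives the vinylogous imide; once the hydrogen bond is gone the enamide settles in the E geometry needed for the diene.

Step 4
Reactants: 8 methyl benzyl[(1E)-3-oxobut-1-en-1-yl]carbamate
Product: 9 methyl benzyl[(1E)-3-(tert-butyldimethylsilyloxy)buta-1,3-dien-1-yl]carbamate
Conditions: NaN(SiMe3)2, THF, −78 °C; then TBSCl, −78 °C → rt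
Reagents that add atoms: tert-butyldimethylsilyl chloride, CC(C)(C)[Si](C)(C)Cl
Why: Kinetic deprotonation of the methyl ketone and O-silylation (silyl enol ether formation) give the 2-siloxy diene; the carbamate nitrogen is not basic, which makes the diene compatible with a cationic Lewis acid.

Step 5
Reactants: 9 methyl benzyl[(1E)-3-(tert-butyldimethylsilyloxy)buta-1,3-dien-1-yl]carbamate; 4 (E)-2-methylhept-2-en-5-ynal
Product: 11 (1S,6R)-6-(but-2-yn-1-yl)-1-methyl-4-oxocyclohex-2-ene-1-carbaldehyde, via silyl enol ether cycloadduct 10 (not isolated)
Conditions: (S,S)-(salen)CrSbF6 (5–10 mol %), 4 Å MS, CH2Cl2, −40 °C → rt; then TFA, wet CH2Cl2, 0 °C → rt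
Reagents that add atoms: none
Why: The cationic chromium centre (trivalent chromium) binds the formyl oxygen of 4 and lowers its LUMO, and the diene 9 adds in a concerted but asynchronous [4+2] process in which the CH2 terminus C4 bonds to the β-carbon C5 ahead of the bond from the nitrogen-bearing C1 to the α-carbon C10. The closest known reaction type is the (salen)chromium-catalysed Diels–Alder reaction of 1-(acylamino)-3-siloxybutadienes with α-substituted acroleins, which gives the same 4-formyl-4-alkylcyclohexenone unit; a carbamate is used on nitrogen because a basic dialkylamino diene would bind the Lewis acid and would also react without it. Ring A is closed by an intermolecular cycloaddition, so the six-membered ring forms from two components with no ring-closure constraint. C10 is set by the catalyst, which shields one face of the coordinated enal, and C5 follows from C10 because the addition is suprafacial on the E alkene, so that the formyl carbon C9 and the butynyl CH2 C6 end up trans. The C1 centre of 10 depends on the endo or exo orientation and is deleted when acid ionises the allylic carbamate with the push of the silyl enol ether and releases the enone. Regioselectivity is required and is secured by the matched donor effects of the carbamate nitrogen and the siloxy group, which make C4 the nucleophilic terminus; the isolated alkyne is a far poorer dienophile than the coordinated enal, so it should not compete. The formyl group of 11 sits on a quaternary carbon and cannot enolise, so the acid treatment does not endanger C10.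

Step 6
Reactants: 11 (1S,6R)-6-(but-2-yn-1-yl)-1-methyl-4-oxocyclohex-2-ene-1-carbaldehyde
Product: 12 (4S,5R)-5-(but-2-yn-1-yl)-4-(2-methoxyethenyl)-4-methylcyclohex-2-en-1-one (E/Z mixture)
Conditions: MeOCH2PPh3Cl, KN(SiMe3)2, THF, 0 °C; then 11, −78 → 0 °C
Reagents that add atoms: (methoxymethyl)triphenylphosphonium chloride, COC[P+](c1ccccc1)(c1ccccc1)c1ccccc1.[Cl-]
Why: Wittig methoxymethylenation: at low temperature the alkoxy ylide attacks the aldehyde much faster than the less electrophilic enone carbonyl, and the formyl carbon cannot enolise; both enol ether isomers lead to the same oxocarbenium ion in step 9.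

Step 7
Reactants: 12 (4S,5R)-5-(but-2-yn-1-yl)-4-(2-methoxyethenyl)-4-methylcyclohex-2-en-1-one
Product: 14 (4R,5S)-5-(but-2-yn-1-yl)-4-(2-methoxyethenyl)-4,6,6-trimethylcyclohex-2-en-1-one, via monomethyl enone 13 (not isolated)
Conditions: LiN(iPr)2, THF, −78 °C; MeI, −78 → 0 °C; then LiN(iPr)2, DMPU, −78 °C; MeI, −78 °C → rt
Reagents that add atoms: iodomethane, CI
Why: Two kinetic α'-enolate alkylations: in 12 the only acidic hydrogens are at C4 (C2 is vinylic and C10 is quaternary), so both methyl groups must enter there; the C4 centre of 13 is erased by the second methylation, and C5, which has no acidic hydrogen, is untouched (its descriptor changes only through the priority rules).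

Step 8
Reactants: 14 (4R,5S)-5-(but-2-yn-1-yl)-4-(2-methoxyethenyl)-4,6,6-trimethylcyclohex-2-en-1-one
Product: 15 (3S,4R)-3-(but-2-yn-1-yl)-4-(2-methoxyethenyl)-2,2,4-trimethylcyclohexan-1-one
Conditions: [(Ph3P)CuH]6 (0.5 equiv), wet toluene, rt
Reagents that add atoms: none
Why: Copper hydride conjugate reduction: hydride goes to C1 of the enone and water protonates the copper enolate; the unactivated internal alkyne and the enol ether are not reduced under these conditions, which is why hydrogenation is avoided.

Step 9
Reactants: 15 (3S,4R)-3-(but-2-yn-1-yl)-4-(2-methoxyethenyl)-2,2,4-trimethylcyclohexan-1-one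
Product: 16 (1R,4aS,8aR)-2,5,5,8a-tetramethyl-6-oxo-1,4,4a,5,6,7,8,8a-octahydronaphthalene-1-carbaldehyde
Conditions: Ph3PAuNTf2 (5 mol %), CH2Cl2/H2O (10:1), 0 °C → rt
Reagents that add atoms: water, O
Why: Gold-catalysed enol ether–alkyne carbocyclisation of a 1,6-enyne in the 6-endo-dig mode: the cationic gold complex (monovalent gold) activates C7≡C8, the enol ether carbon C9 attacks C8 anti to the metal, protodeauration leaves the C7=C8 alkene and water hydrolyses the C11 oxocarbenium ion to the aldehyde. The trans-diequatorial arms on C10 and C5 favour closure to a trans-decalin over a 5-exo closure to a strained trans-hydrindane, and C9 is set in a chair-like transition state that is expected to place the C11 arm equatorial, cis to the C10 methyl.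

Step 10
Reactants: 16 (1R,4aS,8aR)-2,5,5,8a-tetramethyl-6-oxo-1,4,4a,5,6,7,8,8a-octahydronaphthalene-1-carbaldehyde
Product: 17 (4aR,5R,8aS)-5-(hydroxymethyl)-1,1,4a,6-tetramethyl-3,4,4a,5,8,8a-hexahydronaphthalen-2(1H)-one
Conditions: NaBH4 (0.5 equiv), EtOH/CH2Cl2 (3:7), −78 °C; AcOH quench
Reagents that add atoms: none
Why: Chemoselective borohydride reduction: at −78 °C the aldehyde is reduced much faster than the C3 ketone, which is shielded by the adjacent gem-dimethyl group, and hydride addition should be faster than enolisation at C9, so the configuration and the alkene position are kept.

Step 11
Reactants: 17 (4aR,5R,8aS)-5-(hydroxymethyl)-1,1,4a,6-tetramethyl-3,4,4a,5,8,8a-hexahydronaphthalen-2(1H)-one; 18 umbelliferone (7-hydroxy-2H-chromen-2-one)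
Product: 19 7-{[(1R,4aS,8aR)-2,5,5,8a-tetramethyl-6-oxo-1,4,4a,5,6,7,8,8a-octahydronaphthalen-1-yl]methoxy}-2H-chromen-2-one
Conditions: PPh3, DIAD, THF, 0 °C → rt
Reagents that add atoms: none
Why: Mitsunobu etherification: the acidic phenol protonates the betaine and its phenoxide displaces the oxyphosphonium group at the primary C11 (SN2, no stereocentre involved); the neutral conditions leave the lactone, the ketone and the C9–H bond alone.

## Compound list

1 | pent-3-yn-1-ol | CC#CCCO | starting material
2 | 2-(triphenylphosphoranylidene)propanal | CC(C=O)=P(c1ccccc1)(c1ccccc1)c1ccccc1 | starting material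
3 | pent-3-ynal | CC#CCC=O | intermediate
4 | (E)-2-methylhept-2-en-5-ynal | CC#CC/C=C(C)/C=O | intermediate
5 | (E)-4-methoxybut-3-en-2-one | CO/C=C/C(C)=O | starting material
6 | benzylamine | NCc1ccccc1 | starting material
7 | (Z)-4-(benzylamino)but-3-en-2-one | CC(=O)/C=C\NCc1ccccc1 | intermediate
8 | methyl benzyl[(1E)-3-oxobut-1-en-1-yl]carbamate | COC(=O)N(Cc1ccccc1)/C=C/C(C)=O | intermediate
9 | methyl benzyl[(1E)-3-(tert-butyldimethylsilyloxy)buta-1,3-dien-1-yl]carbamate | COC(=O)N(Cc1ccccc1)/C=C/C(=C)O[Si](C)(C)C(C)(C)C | intermediate
10 | methyl benzyl[5-(but-2-yn-1-yl)-6-formyl-6-methyl-3-(tert-butyldimethylsilyloxy)cyclohex-2-en-1-yl]carbamate, drawn as the endo adduct (carbamate cis to formyl, formyl trans to butynyl) | O=C[C@]1(C)[C@H](N(Cc2ccccc2)C(=O)OC)C=C(O[Si](C)(C)C(C)(C)C)C[C@H]1CC#CC | intermediate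
11 | (1S,6R)-6-(but-2-yn-1-yl)-1-methyl-4-oxocyclohex-2-ene-1-carbaldehyde (formyl and butynyl trans) | O=C[C@]1(C)C=CC(=O)C[C@H]1CC#CC | intermediate
12 | (4S,5R)-5-(but-2-yn-1-yl)-4-(2-methoxyethenyl)-4-methylcyclohex-2-en-1-one, E/Z mixture | COC=C[C@]1(C)C=CC(=O)C[C@H]1CC#CC | intermediate
13 | 5-(but-2-yn-1-yl)-4-(2-methoxyethenyl)-4,6-dimethylcyclohex-2-en-1-one, ring centres C4 and C5 as in 12, both C6 epimers, E/Z mixture | COC=C[C@]1(C)C=CC(=O)C(C)[C@H]1CC#CC | intermediate
14 | (4R,5S)-5-(but-2-yn-1-yl)-4-(2-methoxyethenyl)-4,6,6-trimethylcyclohex-2-en-1-one, E/Z mixture | COC=C[C@]1(C)C=CC(=O)C(C)(C)[C@H]1CC#CC | intermediate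
15 | (3S,4R)-3-(but-2-yn-1-yl)-4-(2-methoxyethenyl)-2,2,4-trimethylcyclohexan-1-one, E/Z mixture | COC=C[C@]1(C)CCC(=O)C(C)(C)[C@H]1CC#CC | intermediate
16 | (1R,4aS,8aR)-2,5,5,8a-tetramethyl-6-oxo-1,4,4a,5,6,7,8,8a-octahydronaphthalene-1-carbaldehyde | CC1=CC[C@@H]2C(C)(C)C(=O)CC[C@@]2(C)[C@@H]1C=O | intermediate
17 | (4aR,5R,8aS)-5-(hydroxymethyl)-1,1,4a,6-tetramethyl-3,4,4a,5,8,8a-hexahydronaphthalen-2(1H)-one | CC1=CC[C@@H]2C(C)(C)C(=O)CC[C@@]2(C)[C@@H]1CO | intermediate
18 | umbelliferone (7-hydroxy-2H-chromen-2-one) | Oc1ccc2ccc(=O)oc2c1 | starting material
19 | 7-{[(1R,4aS,8aR)-2,5,5,8a-tetramethyl-6-oxo-1,4,4a,5,6,7,8,8a-octahydronaphthalen-1-yl]methoxy}-2H-chromen-2-one | CC1=CC[C@@H]2C(C)(C)C(=O)CC[C@@]2(C)[C@@H]1COc1ccc2ccc(=O)oc2c1 | target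

## Step count and least certain steps

Total: 11 steps. Longest linear sequence: 10 steps (steps 2, 3, 4, 5, 6, 7, 8, 9, 10, 11).

Step 5 (key step). The most likely failure is sluggish cycloaddition: the dienophile is trisubstituted and the carbamate diene is less electron-rich than an amino diene. The reaction may then need a higher temperature, where enantioselection erodes and the diene is slowly hydrolysed. The fallback changes the mode of activation and the diene. It sets out from 4 and the commercial (E)-1-(dimethylamino)-3-(tert-butyldimethylsilyloxy)buta-1,3-diene F1, which is far more reactive. These are combined under hydrogen-bond catalysis by α,α,α',α'-tetra(1-naphthyl)-2,2-dimethyl-1,3-dioxolane-4,5-dimethanol (20 mol %, toluene, −78 → −40 °C; antipode chosen for the required face) to give the amino cycloadduct F2. Treatment of the crude F2 with HF in MeCN at 0 °C expels dimethylamine and returns the route at 11.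

Step 9. The most likely failure is poor facial selectivity at C9 during C–C bond formation, because the enol ether can turn either face toward C8, and the preference for an equatorial C11 arm is an expectation, not a certainty. Later drift of the C9–H bond by enolisation of the β,γ-unsaturated aldehyde is a related danger. Competing 5-exo closure and participation of the C3 carbonyl oxygen are secondary concerns; a bulkier biaryl phosphine on gold would be tried first for these. The fallback sets C9 by kinetic protonation instead of by ring closure. It sets out from 16 obtained as a mixture of C9 epimers. KN(SiMe3)2 (2.2 equiv, THF, −78 °C) converts both epimers into the same dipotassium bis-enolate F3 (extended enolate over C11, C9, C8 and C7, plus the C3 enolate). A fast quench with AcOH at −78 °C protonates the extended enolate at its α-carbon C9 on the axial face anti to the C10 methyl and leaves C7=C8 in place. The route is rejoined at 16 as one epimer.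

Step 1. The most likely failure is isomerisation of the β,γ-alkynyl aldehyde to an allenyl aldehyde before it is olefinated, because the formyl-stabilised ylide reacts slowly and needs warming. The fallback uses a faster ylide and a redox adjustment. It sets out from 1: the same periodinane oxidation is run with ethyl 2-(triphenylphosphoranylidene)propanoate at rt, which should trap 3 quickly as ethyl (E)-2-methylhept-2-en-5-ynoate F4. Reduction with (iBu)2AlH (CH2Cl2, −78 °C) gives (E)-2-methylhept-2-en-5-yn-1-ol F5, and MnO2 (CH2Cl2, rt) returns the route at 4.

Step 11. The most likely failure is slow displacement at C11, which is flanked by the tertiary allylic C9 and the quaternary C10, so that the activated alcohol is diverted to alkylation of the hydrazide or to elimination. The fallback separates activation from substitution. It sets out from 17: MsCl and Et3N (CH2Cl2, 0 °C) give the methanesulfonate F6, and heating F6 with 18 and Cs2CO3 in DMF at 50–60 °C (Williamson etherification) returns the route at 19.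

## Further compounds

F1 | step 5 | (E)-1-(dimethylamino)-3-(tert-butyldimethylsilyloxy)buta-1,3-diene | CN(C)/C=C/C(=C)O[Si](C)(C)C(C)(C)C
F2 | step 5 | 6-(but-2-yn-1-yl)-2-(dimethylamino)-1-methyl-4-(tert-butyldimethylsilyloxy)cyclohex-3-ene-1-carbaldehyde, drawn as the endo adduct (amino cis to formyl, formyl trans to butynyl) | O=C[C@]1(C)[C@H](N(C)C)C=C(O[Si](C)(C)C(C)(C)C)C[C@H]1CC#CC
F3 | step 9 | dipotassium bis-enolate of 16 (C11 extended enolate and C3 enolate; C5 and C10 as in 16) | [K+].[K+].CC1=CC[C@@H]2C(C)(C)C([O-])=CC[C@@]2(C)C1=C[O-]
F4 | step 1 | ethyl (E)-2-methylhept-2-en-5-ynoate | CCOC(=O)/C(C)=C/CC#CC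
F5 | step 1 | (E)-2-methylhept-2-en-5-yn-1-ol | CC#CC/C=C(C)/CO
F6 | step 11 | methanesulfonate of 17, [(1R,4aS,8aR)-2,5,5,8a-tetramethyl-6-oxo-1,4,4a,5,6,7,8,8a-octahydronaphthalen-1-yl]methyl methanesulfonate | CC1=CC[C@@H]2C(C)(C)C(=O)CC[C@@]2(C)[C@@H]1COS(C)(=O)=O
A1 | alternative 1 | methyl (5S,8E)-4,4,8-trimethyl-3-oxo-10-[(2-oxo-2H-chromen-7-yl)oxy]-5-(prop-1-en-2-yl)dec-8-enoate | COC(=O)CC(=O)C(C)(C)[C@H](C(C)=C)CC/C(C)=C/COc1ccc2ccc(=O)oc2c1
A2 | alternative 1 | 2-methoxycarbonyl derivative of 19, C2=C3 enol form | CC1=CC[C@@H]2C(C)(C)C(O)=C(C(=O)OC)C[C@@]2(C)[C@@H]1COc1ccc2ccc(=O)oc2c1
A3 | alternative 2 | 7-ethenyl-6,6,8-trimethyl-1,4-dioxaspiro[4.5]dec-7-ene | C=CC1=C(C)CCC2(OCCO2)C1(C)C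
A4 | alternative 2 | but-2-ynal | CC#CC=O
A5 | alternative 2 | C3 ethylene ketal of ent-drima-5,8-dien-11-al | CC1=C(C=O)[C@]2(C)CCC3(OCCO3)C(C)(C)C2=CC1
A6 | alternative 3 | 2,4-dimethyl-3-{(2Z)-3-[(2S)-oxiran-2-yl]but-2-en-1-yl}phenol | Cc1ccc(O)c(C)c1C/C=C(/C)[C@H]1CO1
A7 | alternative 3 | 5-(hydroxymethyl)-1,4a,6-trimethyl-5,8-dihydronaphthalen-2(4aH)-one, hydroxymethyl cis to the ring-fusion methyl | CC1=CCC2=C(C)C(=O)C=C[C@@]2(C)[C@@H]1CO
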